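**Plan**

1. Retrosynthesis: remove the C4 senecioate, take C8=O back to an (8R)-silyloxy carbinol and C2=C3 back to an alkyne, then cut the C4–C5 diol bond (pinacol) to an open-chain keto-ynal. Further cuts: C3–C4 (formyl), C8–C9 (vinyl + Weinreb amide), and the bonds at quaternary C1 (allylic substitution on geranyl phosphate).
2. Forward: geraniol → C1 by Cu-catalysed SN2′ alkynylation → side-chain carbinol → C9=C10 vinyl bromide → ynone (C8–C9) → Z-enone/ynal chain → SmI2 pinacol closes the 11-membered ring at C4–C5 → acylation, Lindlar reduction, C8 oxidation, desilylation.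
3. Stereochemistry: C1 from the chiral NHC–Cu catalyst; side-chain carbinol from Shi epoxidation; C8 (temporary) from CBS reduction; C5 from C8 by A(1,3) strain and C4 from the coupling geometry in the pinacol step. Z-alkenes: C9=C10 from the bromo-ylide Wittig, C6=C7 and C2=C3 from Lindlar reductions.
4. Enabling feature: Z-C6=C7, Z-C9=C10, the gem-disubstituted C1 and the linear C1–C2≡C3–C4 rod fold the chain so that C4 lies beside C5. The alkyne and the C8 silyloxy stereocentre are temporary helpers, removed in steps 23 and 25.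

Key step: step 21

Remark: ring atoms are numbered C1 (quaternary), C2=C3, C4 (acyloxy), C5 (tertiary carbinol), C6=C7, C8 (C=O), C9 (CH2OH-bearing), C10, C11. The target is treated as the open hydroxy enone drawn. The (8R) epimer is assumed to be the matched controller on the A(1,3) model below; this is a model prediction, not a certainty. (S)-But-3-yn-2-ol only keeps intermediates single diastereomers; its centre is erased in step 20.

**Route**

Step 1
Reactants: 1 geraniol
Product: 2 geranyl diethyl phosphate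
Conditions: (EtO)2P(O)Cl, pyridine, DMAP (cat.), CH2Cl2, 0 °C
Reagents that add atoms: diethyl chlorophosphate, CCOP(=O)(Cl)OCC
Why: O-phosphorylation of the primary allylic alcohol gives the E-trisubstituted allylic phosphate used for copper-catalysed SN2′ substitution.

Step 2
Reactants: 2 geranyl diethyl phosphate; 3 ethynyltrimethylsilane
Product: 5 [(3S)-3-ethenyl-3,7-dimethyloct-6-en-1-yn-1-yl]trimethylsilane, via alkynylalane 4 (not isolated)
Conditions: 3, i-Bu2AlH, Et3N (cat.), hexanes, 0 °C → rt; then 2, CuCl2·2H2O (cat.), enantiopure sulfonate-bearing imidazolinium salt (NHC precursor, cat.), THF, −30 °C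
Reagents that add atoms: none
Why: Copper-catalysed enantioselective allylic substitution of a trisubstituted allylic phosphate by an alkynylalane; γ-attack creates quaternary C1 with alkynyl (C2≡C3) and vinyl (C11=C10) groups, and the ligand enantiomer is chosen to give S.

Step 3
Reactants: 5 enyne
Product: 6 {(3S)-5-[(2R)-3,3-dimethyloxiran-2-yl]-3-ethenyl-3-methylpent-1-yn-1-yl}trimethylsilane
Conditions: D-fructose-derived Shi ketone (cat.), KHSO5, K2CO3, Bu4NHSO4, MeCN/dimethoxymethane/aq. borate buffer, 0 °C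
Reagents that add atoms: potassium peroxymonosulfate, [K+].[O-]S(=O)(=O)OO
Why: Shi epoxidation; the chiral dioxirane attacks only the electron-rich trisubstituted alkene through the spiro transition state, which should give the R epoxide carbon, and leaves the hindered vinyl group and the silylalkyne untouched.

Step 4
Reactants: 6 epoxide
Product: 7 (3R,6S)-6-ethenyl-2,6-dimethyl-8-(trimethylsilyl)oct-1-en-7-yn-3-ol
Conditions: Al(Oi-Pr)3, toluene, 110 °C
Reagents that add atoms: none
Why: Aluminium-alkoxide epoxide-to-allylic-alcohol isomerisation; the tertiary C–O bond opens and a methyl proton is lost, so the secondary C–O bond and its R configuration are kept.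

Step 5
Reactants: 7 allylic alcohol
Product: 8 tert-butyldimethylsilyl ether of 7
Conditions: TBSCl, imidazole, DMF, rt
Reagents that add atoms: tert-butyldimethylsilyl chloride, CC(C)(C)[Si](C)(C)Cl
Why: Standard silylation masks the side-chain carbinol until the last step.

Step 6
Reactants: 8 silyl ether
Product: 10 (3S,6R)-6-[(tert-butyldimethylsilyl)oxy]-3,7-dimethyl-3-[(trimethylsilyl)ethynyl]oct-7-en-1-ol, via alkylborane 9 (not isolated)
Conditions: 9-BBN, THF, 0 °C → rt; then 30% H2O2, aq. NaOAc, 0 °C → rt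
Reagents that add atoms: hydrogen peroxide, OO
Why: Hydroboration–oxidation; 9-BBN adds anti-Markovnikov to the monosubstituted vinyl group in preference to the hindered 1,1-disubstituted alkene and the silylalkyne, turning the vinyl group into C11H2–C10H2OH.

Step 7
Reactants: 10 primary alcohol
Product: 11 (3S,6R)-6-[(tert-butyldimethylsilyl)oxy]-3,7-dimethyl-3-[(trimethylsilyl)ethynyl]oct-7-enal
Conditions: Dess–Martin periodinane, NaHCO3, CH2Cl2, rt
Reagents that add atoms: none
Why: Dess–Martin oxidation gives the aldehyde (C10) without touching silyl groups or alkenes.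

Step 8
Reactants: 11 aldehyde; 12 ethyl 2-bromo-2-(triphenyl-λ5-phosphanylidene)acetate
Product: 13 ethyl (2Z,5S,8R)-2-bromo-8-[(tert-butyldimethylsilyl)oxy]-5,9-dimethyl-5-[(trimethylsilyl)ethynyl]deca-2,9-dienoate
Conditions: CH2Cl2, rt → 40 °C
Reagents that add atoms: none
Why: Wittig olefination with the α-bromo stabilised ylide puts the ester trans and bromine cis to the chain, which fixes the C9=C10 geometry: Br marks the later C8 position and the ester carbon becomes CH2OH.

Step 9
Reactants: 13 bromo enoate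
Product: 14 (2Z,5S,8R)-2-bromo-8-[(tert-butyldimethylsilyl)oxy]-5,9-dimethyl-5-[(trimethylsilyl)ethynyl]deca-2,9-dien-1-ol
Conditions: i-Bu2AlH, CH2Cl2, −78 °C; aq. work-up
Reagents that add atoms: none
Why: 1,2-Reduction of the ester by the aluminium hydride gives the allylic alcohol and leaves the vinyl bromide intact.

Step 10
Reactants: 14 bromo allylic alcohol
Product: 15 tert-butyldiphenylsilyl ether of 14
Conditions: TBDPSCl, imidazole, CH2Cl2, rt
Reagents that add atoms: tert-butyldiphenylsilyl chloride, CC(C)(C)[Si](Cl)(c1ccccc1)c1ccccc1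
Why: Silylation with the robust TBDPS group protects the future CH2OH through the later selective triethylsilyl cleavage.

Step 11
Reactants: 16 (S)-but-3-yn-2-ol
Product: 17 (S)-1-[(but-3-yn-2-yloxy)methyl]-4-methoxybenzene
Conditions: NaH, 4-MeOC6H4CH2Cl, Bu4NI (cat.), THF, 0 °C → rt
Reagents that add atoms: 4-methoxybenzyl chloride, COc1ccc(CCl)cc1
Why: Williamson etherification installs an oxidatively removable group on the future C5 oxygen.

Step 12
Reactants: 17 PMB ether; 18 N-methoxy-N-methylcarbamoyl chloride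
Product: 20 (S)-N-methoxy-4-[(4-methoxybenzyl)oxy]-N-methylpent-2-ynamide, via lithium acetylide 19 (not isolated)
Conditions: n-BuLi, THF, −78 °C; then 18, −78 °C → 0 °C
Reagents that add atoms: none
Why: C-acylation of the lithium acetylide by the carbamoyl chloride gives the Weinreb ynamide that carries C5–C8.

Step 13
Reactants: 15 vinyl bromide; 20 Weinreb ynamide
Product: 22 ynone (15 with Br replaced by the (S)-4-[(4-methoxybenzyl)oxy]pent-2-ynoyl group; C8 ketone), via vinyllithium 21 (not isolated)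
Conditions: t-BuLi (2 equiv), Et2O, −78 °C; then 20, −78 → −40 °C; aq. NH4Cl
Reagents that add atoms: none
Why: Bromine–lithium exchange keeps the alkene geometry, and the Weinreb ketone synthesis stops at the ketone through the chelated tetrahedral intermediate, forming the C8–C9 bond.

Step 14
Reactants: 22 ynone
Product: 23 (8R)-propargylic alcohol
Conditions: (S)-2-methyl-CBS-oxazaborolidine, catecholborane, toluene, −78 °C
Reagents that add atoms: none
Why: Corey–Bakshi–Shibata reduction; the alkynyl flank acts as the small group and the α-branched alkenyl flank as the large one, so the S catalyst should deliver hydride to give 8R.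

Step 15
Reactants: 23 propargylic alcohol
Product: 24 (6Z)-allylic alcohol (C6≡C7 of 23 reduced)
Conditions: H2 (1 atm), Pd/CaCO3–Pb(OAc)2, quinoline, EtOAc, rt
Reagents that add atoms: none
Why: Lindlar semihydrogenation adds hydrogen syn to give Z-C6=C7; the other alkyne, capped by SiMe3 and flanked by quaternary C1, is too hindered to adsorb.

Step 16
Reactants: 24 silylalkyne
Product: 25 terminal alkyne (C3–H)
Conditions: K2CO3, MeOH, rt
Reagents that add atoms: none
Why: Methoxide-mediated protodesilylation frees the C2≡C3–H terminus now that its shielding role is over.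

Step 17
Reactants: 25 alcohol
Product: 26 C8 triethylsilyl ether of 25
Conditions: Et3SiOTf, 2,6-lutidine, CH2Cl2, −78 °C
Reagents that add atoms: triethylsilyl trifluoromethanesulfonate, CC[Si](CC)(CC)OS(=O)(=O)C(F)(F)F
Why: Silylation gives a non-chelating, bulky group at C8 that blocks furan formation from the later Z-hydroxy enone and serves as the stereocontrol element.

Step 18
Reactants: 26 terminal alkyne; 27 N,N-dimethylformamide
Product: 29 ynal (CHO = C4 on C3), via lithium acetylide 28 (not isolated)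
Conditions: n-BuLi, THF, −78 °C; then 27; inverse quench into aq. KH2PO4
Reagents that add atoms: none
Why: Formylation of the lithium acetylide with DMF; the hemiaminal alkoxide collapses to the ynal on buffered work-up.

Step 19
Reactants: 29 PMB ether
Product: 30 (5S)-allylic alcohol
Conditions: DDQ, CH2Cl2/pH 7 buffer, 0 °C
Reagents that add atoms: none
Why: Oxidative cleavage of the p-methoxybenzyl ether by hydride abstraction leaves the silyl ethers and the ynal intact.

Step 20
Reactants: 30 allylic alcohol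
Product: 31 keto-ynal (C4 aldehyde; C5 methyl ketone; 6Z; 8R; 9Z)
Conditions: Dess–Martin periodinane, NaHCO3, CH2Cl2, 0 °C
Reagents that add atoms: none
Why: Buffered Dess–Martin oxidation gives the Z-enone without acid-induced Z/E isomerisation; the product is used at once.

Step 21
Reactants: 31 keto-ynal
Product: 32 (1S,4R,5R,8R,6Z,9Z)-cycloundeca-6,9-dien-2-yne-4,5-diol carrying 1-methyl, 5-methyl, 8-OSiEt3, 9-CH2OTBDPS and the 1-[(3R)-3-(TBS-oxy)-4-methylpent-4-enyl] chain
Conditions: SmI2 (3 equiv), HMPA, THF, −78 °C, slow addition of 31 (high dilution); aq. NH4Cl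
Reagents that add atoms: none
Why: SmI2 (divalent samarium, made more reducing and coordinatively saturated by HMPA) transfers one electron to each carbonyl, and the two trivalent-samarium ketyls combine at C4 and C5 to a bis(samarium) diolate that is protonated on work-up; the closest known reaction type is the SmI2-mediated intramolecular pinacol coupling of keto aldehydes, including closures of alkynyl aldehydes to medium-ring alkynediols. The 11-membered carbocycle closes head-to-head between the two carbonyl carbons (radical–radical combination, so no exo/endo alternative), helped by the folded chain: Z-C6=C7, Z-C9=C10, the gem-disubstituted C1 and the linear C1–C2≡C3–C4 rod hold C4 beside C5. C5 is controlled by the (8R)-silyloxy carbon through A(1,3) strain in the Z-enone ketyl: C8–H eclipses the alkene, the OSiEt3 group covers one face and the tether from C9 brings C4 to the other, which should give 5R. C4 is controlled by the coupling geometry: with an HMPA-saturated samarium on each oxygen the two C–O bonds should lie anti while the alkyne rod has to point back below the enone toward C9, which should give 4R (threo diol). The step needs C4–C5 bonding in preference to bonding through C2 or C7 and to intermolecular dimerisation: C2 is flanked by the quaternary C1, C4–C7 bonding would place the alkyne in a 9-membered ring, and slow addition at −78 °C keeps the ketyl concentration low and suppresses Z/E rotation of the allylic ketyl.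

Step 22
Reactants: 32 diol; 33 3-methylbut-2-enoyl chloride
Product: 34 C4 3-methylbut-2-enoate of 32
Conditions: pyridine, DMAP (cat.), CH2Cl2, 0 °C
Reagents that add atoms: none
Why: Acylpyridinium acylation picks the unhindered secondary propargylic hydroxyl over the tertiary one, and the weak base avoids deconjugation of the acyl group through a vinylketene.

Step 23
Reactants: 34 cycloalkyne ester
Product: 35 (2Z,6Z,9Z)-triene ester
Conditions: H2 (1 atm), Pd/CaCO3–Pb(OAc)2, quinoline, EtOAc, rt
Reagents that add atoms: none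
Why: Lindlar semihydrogenation of the ring alkyne (syn addition) gives Z-C2=C3 and removes the alkyne helper; the di- and trisubstituted alkenes and the enoate are not reduced.

Step 24
Reactants: 35 triethylsilyl ether
Product: 36 (8R)-alcohol
Conditions: HF·pyridine, pyridine, THF, 0 °C
Reagents that add atoms: none
Why: Buffered fluoride cleaves the triethylsilyl ether much faster than the TBS and TBDPS ethers.

Step 25
Reactants: 36 bis-allylic alcohol
Product: 37 (2Z,6Z,9Z)-dienone (C8 ketone)
Conditions: Dess–Martin periodinane, NaHCO3, CH2Cl2, 0 °C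
Reagents that add atoms: none
Why: Oxidation of the doubly allylic secondary alcohol erases the temporary C8 stereocentre and gives the cross-conjugated dienone; the tertiary C5 hydroxyl is inert.

Step 26
Reactants: 37 bis-silyl ether
Product: 38 target
Conditions: HF·pyridine (excess), THF, 0 °C → rt
Reagents that add atoms: none
Why: Acidic fluoride removes both remaining silyl ethers without the base that could trigger acyl migration or retro-aldol chemistry of the hydroxy enone.

**Compound list**

1 | geraniol, (2E)-3,7-dimethylocta-2,6-dien-1-ol | CC(C)=CCC/C(C)=C/CO | starting material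
2 | geranyl diethyl phosphate | CC(C)=CCC/C(C)=C/COP(=O)(OCC)OCC | intermediate
3 | ethynyltrimethylsilane | C#C[Si](C)(C)C | starting material
4 | diisobutyl[(trimethylsilyl)ethynyl]alane | CC(C)C[Al](CC(C)C)C#C[Si](C)(C)C | intermediate
5 | [(3S)-3-ethenyl-3,7-dimethyloct-6-en-1-yn-1-yl]trimethylsilane | CC(C)=CCC[C@](C=C)(C)C#C[Si](C)(C)C | intermediate
6 | {(3S)-5-[(2R)-3,3-dimethyloxiran-2-yl]-3-ethenyl-3-methylpent-1-yn-1-yl}trimethylsilane | CC1(C)O[C@@H]1CC[C@](C=C)(C)C#C[Si](C)(C)C | intermediate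
7 | (3R,6S)-6-ethenyl-2,6-dimethyl-8-(trimethylsilyl)oct-1-en-7-yn-3-ol | C=C(C)[C@H](O)CC[C@](C=C)(C)C#C[Si](C)(C)C | intermediate
8 | tert-butyldimethylsilyl ether of 7 | C=C(C)[C@H](O[Si](C)(C)C(C)(C)C)CC[C@](C=C)(C)C#C[Si](C)(C)C | intermediate
9 | B-alkyl-9-borabicyclo[3.3.1]nonane from 8 (boron on the terminal carbon of the former vinyl group) | C=C(C)[C@H](O[Si](C)(C)C(C)(C)C)CC[C@](CCB1C2CCCC1CCC2)(C)C#C[Si](C)(C)C | intermediate
10 | (3S,6R)-6-[(tert-butyldimethylsilyl)oxy]-3,7-dimethyl-3-[(trimethylsilyl)ethynyl]oct-7-en-1-ol | C=C(C)[C@H](O[Si](C)(C)C(C)(C)C)CC[C@](CCO)(C)C#C[Si](C)(C)C | intermediate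
11 | (3S,6R)-6-[(tert-butyldimethylsilyl)oxy]-3,7-dimethyl-3-[(trimethylsilyl)ethynyl]oct-7-enal | C=C(C)[C@H](O[Si](C)(C)C(C)(C)C)CC[C@](CC=O)(C)C#C[Si](C)(C)C | intermediate
12 | ethyl 2-bromo-2-(triphenyl-λ5-phosphanylidene)acetate | CCOC(=O)C(Br)=P(c1ccccc1)(c1ccccc1)c1ccccc1 | starting material
13 | ethyl (2Z,5S,8R)-2-bromo-8-[(tert-butyldimethylsilyl)oxy]-5,9-dimethyl-5-[(trimethylsilyl)ethynyl]deca-2,9-dienoate | C=C(C)[C@H](O[Si](C)(C)C(C)(C)C)CC[C@](C/C=C(\Br)C(=O)OCC)(C)C#C[Si](C)(C)C | intermediate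
14 | (2Z,5S,8R)-2-bromo-8-[(tert-butyldimethylsilyl)oxy]-5,9-dimethyl-5-[(trimethylsilyl)ethynyl]deca-2,9-dien-1-ol | C=C(C)[C@H](O[Si](C)(C)C(C)(C)C)CC[C@](C/C=C(\Br)CO)(C)C#C[Si](C)(C)C | intermediate
15 | tert-butyldiphenylsilyl ether of 14 (Z-vinyl bromide) | C=C(C)[C@H](O[Si](C)(C)C(C)(C)C)CC[C@](C/C=C(\Br)CO[Si](c1ccccc1)(c1ccccc1)C(C)(C)C)(C)C#C[Si](C)(C)C | intermediate
16 | (S)-but-3-yn-2-ol | C[C@H](O)C#C | starting material
17 | (S)-1-[(but-3-yn-2-yloxy)methyl]-4-methoxybenzene | C[C@H](OCc1ccc(OC)cc1)C#C | intermediate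
18 | N-methoxy-N-methylcarbamoyl chloride | CON(C)C(Cl)=O | starting material
19 | lithium acetylide of 17 | C[C@H](OCc1ccc(OC)cc1)C#C[Li] | intermediate
20 | (S)-N-methoxy-4-[(4-methoxybenzyl)oxy]-N-methylpent-2-ynamide | C[C@H](OCc1ccc(OC)cc1)C#CC(=O)N(C)OC | intermediate
21 | vinyllithium from 15 (Li in place of Br, geometry retained) | C=C(C)[C@H](O[Si](C)(C)C(C)(C)C)CC[C@](C/C=C(\[Li])CO[Si](c1ccccc1)(c1ccccc1)C(C)(C)C)(C)C#C[Si](C)(C)C | intermediate
22 | ynone: C8 ketone between the Z-alkenyl unit and the (S)-4-(PMB-oxy)pent-2-ynyl unit (C1 S, side chain R) | C=C(C)[C@H](O[Si](C)(C)C(C)(C)C)CC[C@](C/C=C(\C(=O)C#C[C@H](C)OCc1ccc(OC)cc1)CO[Si](c1ccccc1)(c1ccccc1)C(C)(C)C)(C)C#C[Si](C)(C)C | intermediate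
23 | (8R)-propargylic alcohol from 22 | C=C(C)[C@H](O[Si](C)(C)C(C)(C)C)CC[C@](C/C=C(\[C@H](O)C#C[C@H](C)OCc1ccc(OC)cc1)CO[Si](c1ccccc1)(c1ccccc1)C(C)(C)C)(C)C#C[Si](C)(C)C | intermediate
24 | (6Z,8R)-allylic alcohol (C6=C7 Z) | C=C(C)[C@H](O[Si](C)(C)C(C)(C)C)CC[C@](C/C=C(\[C@H](O)/C=C\[C@H](C)OCc1ccc(OC)cc1)CO[Si](c1ccccc1)(c1ccccc1)C(C)(C)C)(C)C#C[Si](C)(C)C | intermediate
25 | 24 with terminal alkyne (alkynyl SiMe3 removed) | C=C(C)[C@H](O[Si](C)(C)C(C)(C)C)CC[C@](C/C=C(\[C@H](O)/C=C\[C@H](C)OCc1ccc(OC)cc1)CO[Si](c1ccccc1)(c1ccccc1)C(C)(C)C)(C)C#C | intermediate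
26 | C8 triethylsilyl ether of 25 | C=C(C)[C@H](O[Si](C)(C)C(C)(C)C)CC[C@](C/C=C(\[C@H](O[Si](CC)(CC)CC)/C=C\[C@H](C)OCc1ccc(OC)cc1)CO[Si](c1ccccc1)(c1ccccc1)C(C)(C)C)(C)C#C | intermediate
27 | N,N-dimethylformamide | CN(C)C=O | starting material
28 | lithium acetylide of 26 | C=C(C)[C@H](O[Si](C)(C)C(C)(C)C)CC[C@](C/C=C(\[C@H](O[Si](CC)(CC)CC)/C=C\[C@H](C)OCc1ccc(OC)cc1)CO[Si](c1ccccc1)(c1ccccc1)C(C)(C)C)(C)C#C[Li] | intermediate
29 | ynal (C4 aldehyde on C3) | C=C(C)[C@H](O[Si](C)(C)C(C)(C)C)CC[C@](C/C=C(\[C@H](O[Si](CC)(CC)CC)/C=C\[C@H](C)OCc1ccc(OC)cc1)CO[Si](c1ccccc1)(c1ccccc1)C(C)(C)C)(C)C#CC=O | intermediate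
30 | ynal with free (5S)-hydroxyl | C=C(C)[C@H](O[Si](C)(C)C(C)(C)C)CC[C@](C/C=C(\[C@H](O[Si](CC)(CC)CC)/C=C\[C@H](C)O)CO[Si](c1ccccc1)(c1ccccc1)C(C)(C)C)(C)C#CC=O | intermediate
31 | keto-ynal (C4 aldehyde, C5 methyl ketone, 6Z, 8R, 9Z) | C=C(C)[C@H](O[Si](C)(C)C(C)(C)C)CC[C@](C/C=C(\[C@H](O[Si](CC)(CC)CC)/C=C\C(C)=O)CO[Si](c1ccccc1)(c1ccccc1)C(C)(C)C)(C)C#CC=O | intermediate
32 | (1S,4R,5R,8R,6Z,9Z)-cycloundeca-6,9-dien-2-yne-4,5-diol with 1-Me, 5-Me, 8-OSiEt3, 9-CH2OTBDPS and the (3R)-3-(TBS-oxy)-4-methylpent-4-enyl chain on C1 | C=C(C)[C@H](O[Si](C)(C)C(C)(C)C)CC[C@]1(C)C#C[C@@H](O)[C@](C)(O)/C=C\[C@@H](O[Si](CC)(CC)CC)/C(CO[Si](c2ccccc2)(c2ccccc2)C(C)(C)C)=C\C1 | intermediate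
33 | 3-methylbut-2-enoyl chloride | CC(C)=CC(Cl)=O | starting material
34 | C4 3-methylbut-2-enoate of 32 | C=C(C)[C@H](O[Si](C)(C)C(C)(C)C)CC[C@]1(C)C#C[C@@H](OC(=O)C=C(C)C)[C@](C)(O)/C=C\[C@@H](O[Si](CC)(CC)CC)/C(CO[Si](c2ccccc2)(c2ccccc2)C(C)(C)C)=C\C1 | intermediate
35 | (1S,4R,5R,8R,2Z,6Z,9Z)-triene ester | C=C(C)[C@H](O[Si](C)(C)C(C)(C)C)CC[C@]1(C)/C=C\[C@@H](OC(=O)C=C(C)C)[C@](C)(O)/C=C\[C@@H](O[Si](CC)(CC)CC)/C(CO[Si](c2ccccc2)(c2ccccc2)C(C)(C)C)=C\C1 | intermediate
36 | (8R)-alcohol from 35 | C=C(C)[C@H](O[Si](C)(C)C(C)(C)C)CC[C@]1(C)/C=C\[C@@H](OC(=O)C=C(C)C)[C@](C)(O)/C=C\[C@@H](O)/C(CO[Si](c2ccccc2)(c2ccccc2)C(C)(C)C)=C\C1 | intermediate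
37 | (1S,4R,5R,2Z,6Z,9Z)-dienone, bis-silyl ether of the target | C=C(C)[C@H](O[Si](C)(C)C(C)(C)C)CC[C@]1(C)/C=C\[C@@H](OC(=O)C=C(C)C)[C@](C)(O)/C=C\C(=O)/C(CO[Si](c2ccccc2)(c2ccccc2)C(C)(C)C)=C\C1 | intermediate
38 | target (1S,4R,5R; side-chain carbinol R; 2Z,6Z,9Z) | C=C(C)[C@H](O)CC[C@]1(C)/C=C\[C@@H](OC(=O)C=C(C)C)[C@](C)(O)/C=C\C(=O)/C(CO)=C\C1 | target

**Count and risks**

Total steps: 26. Longest linear sequence: 24 (steps 1–10 and 13–26).

Steps most likely to fail:

1. Step 21. What may go wrong: the two samarium-bound oxygens bridge on one metal during C–C bond formation (closed instead of open coupling geometry), so that the facial selectivity at C4 is low or reversed and the erythro diol forms. Fallback: it sets out from 31, which is cyclised as before; the C4-epimeric diol F1 (or the epimer mixture) is oxidised at the propargylic position with MnO2 to the cyclic α-hydroxy ynone F2. The C4 ketone of F2 is then reduced under reagent control by Noyori transfer hydrogenation with RuCl(TsDPEN)(p-cymene) (enantiomer giving 4R; HCO2H/Et3N), the alkynyl group acting as the small flank, and the route is rejoined at 32.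

2. Step 2. What may go wrong: attack at the primary carbon (SN2) or weak enantiofacial discrimination when the silyl-substituted alkynylalane meets an all-alkyl allylic phosphate. Fallback: it sets out from 1; Sharpless asymmetric epoxidation (Ti(Oi-Pr)4, D-(−)-diethyl tartrate, t-BuOOH) gives (2R,3R)-2,3-epoxygeraniol F3. Et2AlC≡CSiMe3 opens F3 at the tertiary C3 with inversion to the diol F4, which is converted with thiocarbonyldiimidazole into the cyclic thiocarbonate F5. Corey–Winter olefination of F5 with P(OMe)3 at 110 °C then gives the vinyl group, and the route is rejoined at 5.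

3. Step 14. What may go wrong: poor facial discrimination between the alkenyl and alkynyl flanks of the cross-conjugated ketone. Fallback: it sets out from 15; bromine–lithium exchange (t-BuLi) and trapping with DMF give the enal F6 (C8 aldehyde). Catalyst-controlled asymmetric alkynylation of F6 with alkyne 17 (Me2Zn, ProPhenol ligand, Ph3P=O, toluene) forms the C7–C8 bond and the 8R carbinol in one operation, and the route is rejoined at 23.

Further compounds
F1 | step 21 | (4S)-epimer of 32 (erythro diol) | C=C(C)[C@H](O[Si](C)(C)C(C)(C)C)CC[C@]1(C)C#C[C@H](O)[C@](C)(O)/C=C\[C@@H](O[Si](CC)(CC)CC)/C(CO[Si](c2ccccc2)(c2ccccc2)C(C)(C)C)=C\C1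
F2 | step 21 | cyclic α-hydroxy ynone (C4 ketone, 5R tertiary alcohol) | C=C(C)[C@H](O[Si](C)(C)C(C)(C)C)CC[C@]1(C)C#CC(=O)[C@](C)(O)/C=C\[C@@H](O[Si](CC)(CC)CC)/C(CO[Si](c2ccccc2)(c2ccccc2)C(C)(C)C)=C\C1
F3 | step 2 | (2R,3R)-2,3-epoxygeraniol | CC(C)=CCC[C@@]1(C)O[C@@H]1CO
F4 | step 2 | (2S,3R)-3,7-dimethyl-3-[(trimethylsilyl)ethynyl]oct-6-ene-1,2-diol | CC(C)=CCC[C@]([C@H](O)CO)(C)C#C[Si](C)(C)C
F5 | step 2 | cyclic thiocarbonate (1,3-dioxolane-2-thione) of F4 | CC(C)=CCC[C@]([C@H]1COC(=S)O1)(C)C#C[Si](C)(C)C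
F6 | step 14 | enal: 15 with CHO (C8) in place of Br | C=C(C)[C@H](O[Si](C)(C)C(C)(C)C)CC[C@](C/C=C(\C=O)CO[Si](c1ccccc1)(c1ccccc1)C(C)(C)C)(C)C#C[Si](C)(C)C
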